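Reading the alpha run at 4.0 min is the pitfall, because the flask holds more D, 2.0 M against 1.3 M, at the same equivalents of E, and so runs further along in a given time.

| flask | D | E | remark | time | volume of the second phase over the first |
|---|---|---|---|---|---|
| alpha | 1.3 M | 1.5 equiv | run made earlier |  |  |
| eta | 2 M | 3 equiv | run made earlier |  |  |
| flask | 2.0 M | 1.50 equiv |  | 4.0 min | 2.0 |

- alpha (time / min: X / %): 0.417: 3; 0.667: 9; 1.33: 16; 2.50: 25; 5.00: 38
- eta (time / min: X / %): 0.417: 8; 1.33: 34; 2.00: 37; 3.00: 44; 5.00: 43

(standard deviation of a reading: 1.5 percentage points)

- in the second phase: E; everything else is in the first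
- charges count per volume of the first phase; a concentration in a rate is the amount of a species over the volume of its own phase; every rate counts per litre of the first phase
- the earlier runs were read with a standard deviation of 1.5 percentage points
- the earlier runs hold the two phases in the same ratio of volumes as the flask asked about

- violet: doubling the amount of E, all else as stated
- red: doubling the transfer coefficient of E, all else as stated

- X at 4.0 min, in percent of the D charged
- the change that raises the amount of X at 4.0 min, in percent of the D charged most ("none" if none brings more than 2 percentage points) (violet / red / none)
- amount of X at 4.0 min, in percent of the D charged, after violet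

If the steps are bimolecular and the equivalents are held, percent of X should follow the product of [D] charged and time: the flask has 480 M·s of this dose, the reduced time of second-order kinetics. Alpha's last reading, 38%, stands at a smaller dose, 390 M·s, and alpha was still rising there, so that reading is my lower bound. Eta, at the same [D] with more E, has stopped climbing in its last two readings, 44% and 43%, so I take their mean, 43.5%, as the upper bound. Alpha's gap to that ceiling shrank from 18 percentage points at dose 195 M·s to 5.5 points at dose 390 M·s, and the same shrinking per unit of dose gives my figure, 40.4%.

The forecast says 39%, inside the bracket and just below my figure, and chooses violet with 44%, since "Violet is simply eta's conditions".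

    Z ⇌ E, rate k1*([Z] - [E]/K1) per volume of the first phase (partition coefficient = 0.420, kL = 0.0110 s⁻¹)
    D + Z → X (k = 0.00550 M⁻¹ s⁻¹)
    Z + X → J (k = 0.00310 M⁻¹ s⁻¹)
    X ⇌ Q (K = 0.120, k = 0.0110 s⁻¹)
    2 Z → L (k = 0.00310 M⁻¹ s⁻¹)

At dose 480 M·s the flask gives 39.9%, inside the bracket; violet adds 4.4 points, reaching 44.3%, against 1.2 points from red. The making of X from D and Z had 65% of its turnover up to 4.0 min behind it at 2.00 min, with Z at 0.708 M, and by 4.00 min, with Z at 0.444 M, the step to J had a net turnover of 11.6% of the D charged. The flask with 0.50 M of D has dose 120 M·s, between alpha's 104 M·s and 195 M·s, where alpha read 16% and 25%. That flask gives 23.4%.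

The numbers in the tables come from a simulation with made-up constants; scatter was added.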